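**Assumption (remark on the chemistry):** the face selectivity of the Pd–pyridine-oxazoline arylation of chromone 4 is taken to follow that of 3-substituted cyclohexenones, which calls for the (R)-ligand to reach (S)-9. If the sense proves opposite, the (S)-ligand is used and nothing else changes.

Numbering: benzofuran numbering for the target (O1, C2, C3, C3a, C4–C7, C7a); chromanone numbering for the flavanone (O1, C2, C3, C4, C4a, C5–C8, C8a). The target SMILES encodes the 2,3-trans (2S,3R) isomer.

## The problem

- The target is an 8–5′ neolignan: a 2,3-dihydrobenzofuran with a syringyl ring on C2, an acyloxymethyl group on C3, OMe on C7 and an (E)-3-acyloxypropenyl chain on C5.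
- Closing the ring in racemic form is easy. The difficulty is absolute control of two adjacent benzylic centres on a ring that can reopen.
- C2 is an O-benzylic carbon para to a free phenol, so it can ionise to a p-quinone methide in acid or base. C3 is epimerisable whenever its exocyclic carbon is at the carbonyl level.
- Because trans is the thermodynamic arrangement, only one centre needs an external source of chirality. C2 can control C3 while C3 is α to an ester, and C3 guards C2 once the ester is reduced.
- Both primary alcohols carry the same 4-hydroxybenzoate. One is cinnamylic (no Pd(0), no hydrogenolysis, prone to ionisation), and the three free phenols beside two ester links rule out a basic or reductive deprotection at the end.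
- The feature that makes the key step possible: C3 carries, besides the ring carbon C3a, an exocyclic oxygenated carbon. C3a–C3–C(exo) is the connectivity left by a 1,2-aryl shift. Bonding C3a back to the exocyclic carbon turns the furan ring into the ring O1–C2–C3–C4(=O)–C4a–C8a of a 2-aryl-chroman-4-one (flavanone) whose only stereocentre is C2.
- A second feature: the C3 exocyclic carbon and the side-chain terminus are both CH2O-acyl with the same acid, so they can travel as two esters and be reduced and acylated together.

## Retrosynthesis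

**17 ⇒ 15 + 16.** The two ester C–O bonds are cut, giving triol 15 and two molecules of 4-hydroxybenzoic acid 16. The acyl groups are identical, so one operation installs both. Putting them on last keeps an aryl and an allyl ester away from hydride, base and palladium. The forward reaction must acylate only through the carboxyl group of 16 in the presence of four phenols, and substitute the cinnamyl carbinol without allylic transposition.

**15 ⇒ 14.** Both CH2OH carbons are raised to methyl esters and the syringyl OH is masked as a pivalate. One hydride operation undoes all three. This places C3 α to an ester, which is what the key step delivers, and turns the side chain into an acrylate, which a Heck reaction delivers.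

**14 ⇒ 12 + 13.** The C5–vinyl bond is cut to aryl bromide 12 and methyl acrylate 13. The chain is added after the key step because bromine is inert to iodine(III), acid and Pd(II), whereas an enoate on the migrating ring would add a site for oxidation. It is not added at the flavanone stage because amine base racemises flavanones by retro-oxa-Michael opening.

**12 ⇒ 9 (key).** The C3–C3a bond is cut and C3a is rebonded to the ester carbon, giving flavanone 9. The forward reaction is an oxidative ring contraction through enol ether 10 and iodane 11. Compared with closing the O1–C2 or C3–C3a bond directly, this cut removes one stereocentre and the exocyclic carbon at once. Compound 9 has one stereocentre, and it sits where catalytic conjugate arylation can set it. The forward step must move C4a, not the C2 aryl group, and must not ionise C2. For this reason the para oxygen of the B ring is acylated (pivalate).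

**9 ⇒ 4 + 8.** The C2–aryl bond is cut to chromone 4 and boronic acid 8. Against a chalcone cyclisation, conjugate arylation has reliable catalyst control and runs without base, so the flavanone is not racemised and the pivalate survives.

**4 ⇒ 2 ⇒ 1 and 8 ⇒ 6 ⇒ 5.**
- Chromone 4 comes from bromoacetophenone 2 by one-carbon annulation through enaminone 3. Compound 2 comes from commercial 1 by para-bromination.
- Boronic acid 8 comes from syringol pivalate 6 by sterically directed C–H borylation through boronate 7. Compound 6 comes from syringol 5.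

## Roads not taken

**Alternative 1:** the biomimetic cut of the O1–C2 and C3–C3a bonds (most obvious).
- Forward step: oxidative radical cross-coupling (Ag2O or peroxidase/H2O2) of coniferyl 4-hydroxybenzoate A1 with sinapyl 4-hydroxybenzoate A2.
- It is one step, but it gives the racemate (17 with its enantiomer A3).
- Homo-coupling of A1 and the β–β and β–O–4 modes of A2 compete, and the 4-hydroxybenzoate phenols are additional radical sites.
- A resolution would then be needed on a mixture. The chosen plan sets the absolute configuration by catalysis and gets the relative configuration from a stereospecific shift.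

**Alternative 2:** cut of the C2–C3 bond.
- Forward step: Rh(II)-carbenoid insertion of aryldiazoacetate A4 into the benzylic C–H bond of its syringyl ether.
- The catalyst must set both centres. The kinetic product is usually the cis ester and must be epimerised.
- The very electron-rich syringyl ether favours hydride transfer and ionisation over clean insertion.
- A4 needs a homologated arylacetate, an unstable syringyl halide for the etherification and a diazo transfer. This is a longer run-up than the two-step chromone.

**Alternative 3:** cut of the O1–C2 bond only.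
- Forward step: auxiliary-controlled boron syn-aldol of arylacetyl oxazolidinone A5 with a protected syringaldehyde to adduct A6, then acid-induced closure of the ortho phenol onto the benzylic cation and reductive removal of the auxiliary.
- It is reliable in relative configuration, since C3 directs C2.
- It is stoichiometric in chirality. The α-aryl imide epimerises and undergoes retro-aldol easily with an electron-rich aldehyde.
- The route spends steps on the arylacetic acid, on orthogonal phenol protection and on auxiliary removal. The ring contraction gets the same C3 centre from a catalytic C2 centre in one step.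

Key step: step 6

## Route

**Step 1**
Reactants: 1 1-(2-hydroxy-3-methoxyphenyl)ethan-1-one
Product: 2 1-(5-bromo-2-hydroxy-3-methoxyphenyl)ethan-1-one
Conditions: NBS (1.05 equiv), MeCN, 0 °C → rt
Reagents that add atoms: N-bromosuccinimide, O=C1CCC(=O)N1Br
Why: Electrophilic aromatic bromination; the position para to the phenol OH (meta to the acetyl group) is the only strongly activated free site, both ortho positions being occupied.

**Step 2**
Reactants: 2 1-(5-bromo-2-hydroxy-3-methoxyphenyl)ethan-1-one
Product: 4 6-bromo-8-methoxy-4H-chromen-4-one, via enaminone 3 (not isolated)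
Conditions: Me2NCH(OMe)2, toluene, 100 °C; then conc. HCl, CH2Cl2, 40 °C
Reagents that add atoms: N,N-dimethylformamide dimethyl acetal, COC(OC)N(C)C
Why: Standard enaminone chromone synthesis; condensation at the acetyl CH3 gives 3, and acid-promoted addition of the phenol with loss of dimethylamine closes the pyranone.

**Step 3**
Reactants: 5 2,6-dimethoxyphenol (syringol)
Product: 6 2,6-dimethoxyphenyl pivalate
Conditions: PivCl, Et3N, DMAP (cat.), CH2Cl2, 0 °C → rt
Reagents that add atoms: pivaloyl chloride, CC(C)(C)C(=O)Cl
Why: DMAP-catalysed O-acylation; the pivalate is chosen because it withdraws electron density from the future B ring, resists acid methanolysis and is later removed by hydride.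

**Step 4**
Reactants: 6 2,6-dimethoxyphenyl pivalate
Product: 8 [3,5-dimethoxy-4-(pivaloyloxy)phenyl]boronic acid, via pinacol boronate 7 (not isolated)
Conditions: [Ir(OMe)(cod)]2 (1.5 mol %), dtbpy (3 mol %), B2pin2 (0.6 equiv), THF, 80 °C; then NaIO4, aq. HCl, THF/H2O, rt
Reagents that add atoms: bis(pinacolato)diboron, CC1(C)OB(OC1(C)C)B1OC(C)(C)C(C)(C)O1; water, O
Why: Sterically controlled Ir-catalysed C–H borylation of a 1,2,3-trisubstituted arene goes to C4, the only C–H with no ortho substituent; one-pot periodate cleavage of the pinacol ester gives the free boronic acid.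

**Step 5**
Reactants: 4 6-bromo-8-methoxy-4H-chromen-4-one; 8 [3,5-dimethoxy-4-(pivaloyloxy)phenyl]boronic acid (2 equiv)
Product: 9 4-[(2S)-6-bromo-8-methoxy-4-oxo-3,4-dihydro-2H-chromen-2-yl]-2,6-dimethoxyphenyl pivalate [(S)-flavanone]
Conditions: Pd(OCOCF3)2 (5 mol %), (R)-t-BuPyOx (6 mol %), NH4PF6 (30 mol %), H2O (5 equiv), ClCH2CH2Cl, 60 °C
Reagents that add atoms: none
Why: Pd(II)-catalysed asymmetric conjugate addition of an arylboronic acid to a chromone; the chiral pyridine-oxazoline ligand differentiates the enone faces and sets C2. The cycle stays at Pd(II) without base, so the aryl bromide, the pivalate and the configuration of the flavanone should be preserved.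

**Step 6**
Reactants: 9 4-[(2S)-6-bromo-8-methoxy-4-oxo-3,4-dihydro-2H-chromen-2-yl]-2,6-dimethoxyphenyl pivalate
Product: 12 methyl (2S,3S)-5-bromo-2-[3,5-dimethoxy-4-(pivaloyloxy)phenyl]-7-methoxy-2,3-dihydro-1-benzofuran-3-carboxylate, via enol ether 10 (not isolated), via trans-iodane 11 (not isolated)
Conditions: HC(OMe)3 (solvent), conc. H2SO4 (0.5 equiv), 0 °C → rt; then PhI(OAc)2 (1.3 equiv), rt
Reagents that add atoms: trimethyl orthoformate, COC(OC)OC
Why: This is the hypervalent-iodine oxidative ring contraction of a flavanone, a known semipinacol-type 1,2-aryl shift of chroman-4-ones to trans-2-aryl-2,3-dihydrobenzofuran-3-carboxylates. Acid and orthoformate convert the C4 ketone into enol ether 10; PhI(OAc)2 attacks C3 on the face anti to the C2 aryl group and methanol caps C4, giving the 2,3-trans iodane 11 with aryl and iodanyl groups both equatorial. In that conformer the ring bond C4–C4a is antiperiplanar to C3–I, so C4a migrates from C4 to C3 as iodobenzene leaves, and C4 is pushed out of the ring as a dialkoxycarbenium centre that collapses to the methyl ester. The ring O1–C2–C3–C3a–C7a is therefore formed by contraction of the pyranone (1,2-shift of an aryl carbon with extrusion of C4) and not by a cyclisation, so no exo or endo mode applies. C2 is not touched and keeps its configuration; the new centre C3 is set by substrate control, since iodine anti to the aryl group followed by inversion at C3 places the ester trans to the aryl group, which is also the thermodynamic arrangement. The step needs migration of C4a in preference to the C2 aryl group (isoflavone pathway) and to loss of H (flavone pathway), and it needs the C2–O1 bond to stay intact in acid. The equatorial preference of the C2 aryl group and the ortho oxygen O1 on the migrating carbon secure the first; the 4-pivaloyloxy group between two meta methoxy groups makes the B ring a poor migrating group and a poor stabiliser of a C2 cation.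

**Step 7**
Reactants: 12 methyl (2S,3S)-5-bromo-2-[3,5-dimethoxy-4-(pivaloyloxy)phenyl]-7-methoxy-2,3-dihydro-1-benzofuran-3-carboxylate; 13 methyl acrylate
Product: 14 methyl (2S,3S)-2-[3,5-dimethoxy-4-(pivaloyloxy)phenyl]-7-methoxy-5-[(E)-3-methoxy-3-oxoprop-1-en-1-yl]-2,3-dihydro-1-benzofuran-3-carboxylate
Conditions: Pd2(dba)3 (2 mol %), [HP(t-Bu)3]BF4 (8 mol %), Cy2NMe (1.2 equiv), 1,4-dioxane, rt → 40 °C
Reagents that add atoms: none
Why: Mizoroki–Heck reaction of an unhindered, electron-rich aryl bromide under bulky-phosphine conditions near room temperature; syn-insertion and β-hydride elimination give the E-enoate. The weak hindered amine base should not deprotonate C3, and trans is the stable C3 epimer in any case.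

**Step 8**
Reactants: 14 methyl (2S,3S)-2-[3,5-dimethoxy-4-(pivaloyloxy)phenyl]-7-methoxy-5-[(E)-3-methoxy-3-oxoprop-1-en-1-yl]-2,3-dihydro-1-benzofuran-3-carboxylate
Product: 15 4-[(2S,3R)-3-(hydroxymethyl)-5-[(E)-3-hydroxyprop-1-en-1-yl]-7-methoxy-2,3-dihydro-1-benzofuran-2-yl]-2,6-dimethoxyphenol
Conditions: DIBAL-H (9 equiv), CH2Cl2/toluene, −78 → 0 °C; aq. Rochelle salt
Reagents that add atoms: none
Why: DIBAL-H reduces the saturated ester and, 1,2-selectively, the enoate to the two primary alcohols and cleaves the aryl pivalate in the same operation; this reduction is standard for phenolic 8–5′ diesters. C3 keeps its spatial arrangement (the descriptor changes to R by priority only) and is no longer epimerisable.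

**Step 9**
Reactants: 15 4-[(2S,3R)-3-(hydroxymethyl)-5-[(E)-3-hydroxyprop-1-en-1-yl]-7-methoxy-2,3-dihydro-1-benzofuran-2-yl]-2,6-dimethoxyphenol; 16 4-hydroxybenzoic acid (2.6 equiv)
Product: 17 quiquesetinerviusin B
Conditions: PPh3 (2.6 equiv), DIAD (2.6 equiv), THF, 0 °C → rt
Reagents that add atoms: none
Why: Double Mitsunobu esterification; the carboxylic acid is far more acidic than any phenol present, so only the carboxylate is alkylated and no phenol protection is needed (chemoselective esterification of phenolic acids with alcohols under these conditions is known). Both carbinol carbons are primary and achiral, so the stereocentres are not involved.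

## Compound list

1 | 1-(2-hydroxy-3-methoxyphenyl)ethan-1-one | CC(=O)c1cccc(OC)c1O | starting material
2 | 1-(5-bromo-2-hydroxy-3-methoxyphenyl)ethan-1-one | CC(=O)c1cc(Br)cc(OC)c1O | intermediate
3 | (E)-1-(5-bromo-2-hydroxy-3-methoxyphenyl)-3-(dimethylamino)prop-2-en-1-one | CN(C)/C=C/C(=O)c1cc(Br)cc(OC)c1O | intermediate (not isolated)
4 | 6-bromo-8-methoxy-4H-chromen-4-one | COc1cc(Br)cc2c(=O)ccoc12 | intermediate
5 | 2,6-dimethoxyphenol | COc1cccc(OC)c1O | starting material
6 | 2,6-dimethoxyphenyl pivalate | COc1cccc(OC)c1OC(=O)C(C)(C)C | intermediate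
7 | 2,6-dimethoxy-4-(4,4,5,5-tetramethyl-1,3,2-dioxaborolan-2-yl)phenyl pivalate | COc1cc(B2OC(C)(C)C(C)(C)O2)cc(OC)c1OC(=O)C(C)(C)C | intermediate (not isolated)
8 | [3,5-dimethoxy-4-(pivaloyloxy)phenyl]boronic acid | COc1cc(B(O)O)cc(OC)c1OC(=O)C(C)(C)C | intermediate
9 | 4-[(2S)-6-bromo-8-methoxy-4-oxo-3,4-dihydro-2H-chromen-2-yl]-2,6-dimethoxyphenyl pivalate | COc1cc([C@H]2Oc3c(OC)cc(Br)cc3C(=O)C2)cc(OC)c1OC(=O)C(C)(C)C | intermediate
10 | 4-[(2S)-6-bromo-4,8-dimethoxy-2H-chromen-2-yl]-2,6-dimethoxyphenyl pivalate | COc1cc([C@H]2Oc3c(OC)cc(Br)cc3C(OC)=C2)cc(OC)c1OC(=O)C(C)(C)C | intermediate (not isolated)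
11 | 4-[(2R,3R)-3-[acetoxy(phenyl)-λ3-iodanyl]-6-bromo-4,4,8-trimethoxy-3,4-dihydro-2H-chromen-2-yl]-2,6-dimethoxyphenyl pivalate (2,3-trans; same spatial arrangement at C2 as in 9) | COc1cc([C@H]2Oc3c(OC)cc(Br)cc3C(OC)(OC)[C@@H]2I(OC(C)=O)c2ccccc2)cc(OC)c1OC(=O)C(C)(C)C | intermediate (not isolated)
12 | methyl (2S,3S)-5-bromo-2-[3,5-dimethoxy-4-(pivaloyloxy)phenyl]-7-methoxy-2,3-dihydro-1-benzofuran-3-carboxylate (trans) | COc1cc([C@H]2Oc3c(OC)cc(Br)cc3[C@@H]2C(=O)OC)cc(OC)c1OC(=O)C(C)(C)C | intermediate
13 | methyl acrylate | C=CC(=O)OC | starting material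
14 | methyl (2S,3S)-2-[3,5-dimethoxy-4-(pivaloyloxy)phenyl]-7-methoxy-5-[(E)-3-methoxy-3-oxoprop-1-en-1-yl]-2,3-dihydro-1-benzofuran-3-carboxylate | COc1cc([C@H]2Oc3c(OC)cc(/C=C/C(=O)OC)cc3[C@@H]2C(=O)OC)cc(OC)c1OC(=O)C(C)(C)C | intermediate
15 | 4-[(2S,3R)-3-(hydroxymethyl)-5-[(E)-3-hydroxyprop-1-en-1-yl]-7-methoxy-2,3-dihydro-1-benzofuran-2-yl]-2,6-dimethoxyphenol | COc1cc([C@H]2Oc3c(OC)cc(/C=C/CO)cc3[C@@H]2CO)cc(OC)c1O | intermediate
16 | 4-hydroxybenzoic acid | O=C(O)c1ccc(O)cc1 | starting material
17 | quiquesetinerviusin B, [(2S,3R)-2-(4-hydroxy-3,5-dimethoxyphenyl)-5-[(E)-3-(4-hydroxybenzoyloxy)prop-1-en-1-yl]-7-methoxy-2,3-dihydro-1-benzofuran-3-yl]methyl 4-hydroxybenzoate | COc1cc([C@H]2Oc3c(OC)cc(/C=C/COC(=O)c4ccc(O)cc4)cc3[C@@H]2COC(=O)c2ccc(O)cc2)cc(OC)c1O | target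

## Step count and risks

Total: 9 steps. Longest linear sequence: 7 steps (1 → 2 → 4 → 9 → 12 → 14 → 15 → 17; the branch from 5 is equally long).

**Step 6 (key step).**
- What may go wrong: migration of the C2 aryl group or dehydrogenation in place of the C4a shift, which destroys the C2 centre; acid-induced ionisation of C2–O1, which erodes the enantiomeric purity; oxidation of the methoxylated rings by iodine(III). The bromine and methoxy groups meta to C4a also make the migrating carbon somewhat less electron-rich than in the parent system.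
- Fallback: from 9, the lithium enolate (LiHMDS, THF, −78 °C) is acylated with 2,2,2-trifluoroethyl trifluoroacetate to the 3-trifluoroacetyl flavanone F1. Deacylative diazo transfer (MsN3, Et3N, MeCN) gives the 3-diazoflavanone F2. Irradiation at 365 nm in MeOH/THF triggers a Wolff rearrangement in which the same carbon C4a moves to the carbene carbon C3, and methanol adds to the ring-contracted ketene. The cis ester F3 formed beside 12 is equilibrated to the trans ester with DBU in toluene. The route is rejoined at 12.

**Step 9.**
- What may go wrong: loss of chemoselectivity once the acid is consumed (O-alkylation of a phenol); ionisation of the cinnamyl oxyphosphonium ion, which is stabilised by the para oxygen O1, leading to allylic transposition or oligomers.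
- Fallback: from 15, per-silylation (TBSCl, imidazole, DMF) gives the tris-silyl ether F4. Acid methanolysis of the two alkyl silyl ethers only (CSA cat., MeOH/CH2Cl2, 0 °C) gives the aryl silyl ether diol F5. Steglich esterification with commercial 4-[(tert-butyldimethylsilyl)oxy]benzoic acid (EDC·HCl, DMAP, CH2Cl2), in which no carbinol C–O bond is broken, gives the bis-ester F6. Desilylation of the three aryl silyl ethers with TBAF/AcOH (THF, 0 °C) rejoins the route at 17.

**Step 5.**
- What may go wrong: insufficient face selectivity on this 8-methoxychromone; slow transmetalation or protodeboronation of the electron-poor boronic acid; a sense of induction opposite to the assumption.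
- Fallback: from 4 and 8, the same addition with achiral 2,2′-bipyridine as ligand gives the racemic flavanone (9 together with its enantiomer F7). Kinetic resolution by asymmetric transfer hydrogenation (Cp*RhCl(TsDPEN), HCO2H/Et3N, EtOAc, rt), with the catalyst antipode that reduces the (R)-ketone F7 to the cis-flavan-4-ol F8, leaves (S)-9, which is separated by chromatography. The route is rejoined at 9.

**Step 8.**
- What may go wrong: conjugate reduction of the enoate; slow cleavage of the hindered pivalate that forces higher temperature; hydride opening of the C2–O1 bond once the aluminium phenoxide is formed.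
- Fallback: from 12, Suzuki–Miyaura coupling with commercial (E)-3-[(tert-butyldimethylsilyl)oxy]prop-1-enylboronic acid pinacol ester (Pd(dppf)Cl2, CsF, dioxane/H2O, 60 °C) gives the allyl silyl ether F9, with the side chain already at the alcohol oxidation level. LiAlH4 (THF, 0 °C) reduces the one saturated ester and removes the pivalate to give F10. TBAF/AcOH (THF, 0 °C) removes the silyl group and rejoins the route at 15.

## Further compounds

F1 | step 6 | 4-[(2S)-6-bromo-8-methoxy-4-oxo-3-(trifluoroacetyl)-3,4-dihydro-2H-chromen-2-yl]-2,6-dimethoxyphenyl pivalate (C3 epimers and enol) | COc1cc([C@H]2Oc3c(OC)cc(Br)cc3C(=O)C2C(=O)C(F)(F)F)cc(OC)c1OC(=O)C(C)(C)C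
F2 | step 6 | 4-[(2R)-6-bromo-3-diazo-8-methoxy-4-oxo-3,4-dihydro-2H-chromen-2-yl]-2,6-dimethoxyphenyl pivalate (same spatial arrangement at C2 as in 9) | COc1cc([C@H]2Oc3c(OC)cc(Br)cc3C(=O)C2=[N+]=[N-])cc(OC)c1OC(=O)C(C)(C)C
F3 | step 6 | methyl (2S,3R)-5-bromo-2-[3,5-dimethoxy-4-(pivaloyloxy)phenyl]-7-methoxy-2,3-dihydro-1-benzofuran-3-carboxylate (cis) | COc1cc([C@H]2Oc3c(OC)cc(Br)cc3[C@H]2C(=O)OC)cc(OC)c1OC(=O)C(C)(C)C
F4 | step 9 | tris(tert-butyldimethylsilyl) ether of 15 | COc1cc([C@H]2Oc3c(OC)cc(/C=C/CO[Si](C)(C)C(C)(C)C)cc3[C@@H]2CO[Si](C)(C)C(C)(C)C)cc(OC)c1O[Si](C)(C)C(C)(C)C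
F5 | step 9 | [(2S,3R)-2-[4-(tert-butyldimethylsilyloxy)-3,5-dimethoxyphenyl]-5-[(E)-3-hydroxyprop-1-en-1-yl]-7-methoxy-2,3-dihydro-1-benzofuran-3-yl]methanol | COc1cc([C@H]2Oc3c(OC)cc(/C=C/CO)cc3[C@@H]2CO)cc(OC)c1O[Si](C)(C)C(C)(C)C
F6 | step 9 | tris(tert-butyldimethylsilyl) ether of 17 | COc1cc([C@H]2Oc3c(OC)cc(/C=C/COC(=O)c4ccc(O[Si](C)(C)C(C)(C)C)cc4)cc3[C@@H]2COC(=O)c2ccc(O[Si](C)(C)C(C)(C)C)cc2)cc(OC)c1O[Si](C)(C)C(C)(C)C
F7 | step 5 | 4-[(2R)-6-bromo-8-methoxy-4-oxo-3,4-dihydro-2H-chromen-2-yl]-2,6-dimethoxyphenyl pivalate | COc1cc([C@@H]2Oc3c(OC)cc(Br)cc3C(=O)C2)cc(OC)c1OC(=O)C(C)(C)C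
F8 | step 5 | 4-[(2R,4R)-6-bromo-4-hydroxy-8-methoxy-3,4-dihydro-2H-chromen-2-yl]-2,6-dimethoxyphenyl pivalate (2,4-cis) | COc1cc([C@@H]2Oc3c(OC)cc(Br)cc3[C@H](O)C2)cc(OC)c1OC(=O)C(C)(C)C
F9 | step 8 | methyl (2S,3S)-5-[(E)-3-(tert-butyldimethylsilyloxy)prop-1-en-1-yl]-2-[3,5-dimethoxy-4-(pivaloyloxy)phenyl]-7-methoxy-2,3-dihydro-1-benzofuran-3-carboxylate | COc1cc([C@H]2Oc3c(OC)cc(/C=C/CO[Si](C)(C)C(C)(C)C)cc3[C@@H]2C(=O)OC)cc(OC)c1OC(=O)C(C)(C)C
F10 | step 8 | 4-[(2S,3R)-5-[(E)-3-(tert-butyldimethylsilyloxy)prop-1-en-1-yl]-3-(hydroxymethyl)-7-methoxy-2,3-dihydro-1-benzofuran-2-yl]-2,6-dimethoxyphenol | COc1cc([C@H]2Oc3c(OC)cc(/C=C/CO[Si](C)(C)C(C)(C)C)cc3[C@@H]2CO)cc(OC)c1O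
A1 | alternative 1 | (E)-3-(4-hydroxy-3-methoxyphenyl)prop-2-en-1-yl 4-hydroxybenzoate | COc1cc(/C=C/COC(=O)c2ccc(O)cc2)ccc1O
A2 | alternative 1 | (E)-3-(4-hydroxy-3,5-dimethoxyphenyl)prop-2-en-1-yl 4-hydroxybenzoate | COc1cc(/C=C/COC(=O)c2ccc(O)cc2)cc(OC)c1O
A3 | alternative 1 | (2R,3S)-enantiomer of 17 | COc1cc([C@@H]2Oc3c(OC)cc(/C=C/COC(=O)c4ccc(O)cc4)cc3[C@H]2COC(=O)c2ccc(O)cc2)cc(OC)c1O
A4 | alternative 2 | methyl 2-[5-bromo-2-[[3,5-dimethoxy-4-(triisopropylsilyloxy)phenyl]methoxy]-3-methoxyphenyl]-2-diazoacetate | COC(=O)C(=[N+]=[N-])c1cc(Br)cc(OC)c1OCc1cc(OC)c(O[Si](C(C)C)(C(C)C)C(C)C)c(OC)c1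
A5 | alternative 3 | (4S)-4-benzyl-3-[2-[5-bromo-3-methoxy-2-(methoxymethoxy)phenyl]acetyl]oxazolidin-2-one | COCOc1c(OC)cc(Br)cc1CC(=O)N1[C@@H](Cc2ccccc2)COC1=O
A6 | alternative 3 | (4S)-4-benzyl-3-[(2S,3S)-2-[5-bromo-3-methoxy-2-(methoxymethoxy)phenyl]-3-[3,5-dimethoxy-4-(methoxymethoxy)phenyl]-3-hydroxypropanoyl]oxazolidin-2-one | O=C1OC[C@H](Cc2ccccc2)N1C(=O)[C@@H](c1cc(Br)cc(OC)c1OCOC)[C@H](O)c1cc(OC)c(OCOC)c(OC)c1
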